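The seven-membered ring is closed by an intramolecular vinylogous Mukaiyama aldol reaction: C7, the γ-carbon of a 3-methylbut-2-enoyl group (C10 carbonyl, C9=C8) on the quaternary carbon C1, adds to an aldehyde (C6) on the neighbouring cyclopentane carbon C5. One operation forms the C6–C7 bond, the cycloheptenone ring with the C8=C9 double bond in place, and the C6 carbinol centre. The step exploits the 1,5-dioxygenation C6/C10 of the seven-membered ring, the trans-1,2 disposition of the two arms on the cyclopentane (α-attack would need a trans-bicyclo[3.3.0]octane) and the angular C1 methyl. The precursor is a monocyclic keto aldehyde made from 3-methylcyclopent-2-enone.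

Key step: step 8

Remark: atom labels follow daucane numbering (C1 methyl-bearing ring-fusion carbon, C2/C3 ring CH2, C4 isopropyl carbinol, C5 ring-fusion CH, C6 aroyloxy carbon, C7 ring CH2, C8 methyl-bearing alkene carbon, C9 alkene CH, C10 angeloyloxy carbon); β is the face of the C1 methyl.

Step 1
Reactants: 1 3-methylcyclopent-2-en-1-one; 2 ethynyltrimethylsilane; 3 trimethylsilyl trifluoromethanesulfonate
Product: 6 trimethyl({(3S)-3-methyl-3-[1-(trimethylsilyl)ethenyl]cyclopent-1-en-1-yl}oxy)silane, via alkenylalane 4 (not isolated), via aluminium enolate 5 (not isolated)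
Conditions: 2, DIBAL-H, hexane/THF, 55 °C; then 1, chiral sulfonate-bearing NHC–Ag complex (2.5 mol %), CuCl2·2H2O (5 mol %), THF, −30 °C; then TMSOTf, −78 → 0 °C
Reagents that add atoms: trimethylsilyl trifluoromethanesulfonate (3), C[Si](C)(C)OS(=O)(=O)C(F)(F)F
Why: Hydroalumination puts aluminium on the silyl-bearing alkyne carbon, and NHC–Cu-catalysed enantioselective conjugate addition of this vinylaluminium to the β-methyl enone should set the quaternary centre C1 (ligand enantiomer chosen for S); O-silylation of the aluminium enolate fixes the enolate regiochemistry toward C5.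

Step 2
Reactants: 6 silyl enol ether from step 1; 7 trimethyl orthoformate
Product: 8 (2S,3S)-2-(dimethoxymethyl)-3-methyl-3-[1-(trimethylsilyl)ethenyl]cyclopentan-1-one
Conditions: HC(OMe)3, BF3·OEt2, CH2Cl2, −78 °C
Reagents that add atoms: trimethyl orthoformate (7), COC(OC)OC
Why: Mukaiyama-type addition of the silyl enol ether to the dimethoxycarbenium ion; the electrophile should enter anti to the bulky 1-silylvinyl group on the adjacent quaternary carbon, giving the trans acetal, which is also the thermodynamic epimer of this enolisable centre (C5).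

Step 3
Reactants: 8 keto acetal from step 2; 9 isopropylmagnesium chloride
Product: 10 (1R,2R,3S)-2-(dimethoxymethyl)-3-methyl-1-(propan-2-yl)-3-[1-(trimethylsilyl)ethenyl]cyclopentan-1-ol
Conditions: i-PrMgCl, LaCl3·2LiCl, THF, −20 → 0 °C; aq. NH4Cl
Reagents that add atoms: isopropylmagnesium chloride (9), CC(C)[Mg]Cl
Why: Lanthanide-promoted Grignard 1,2-addition suppresses enolisation and β-hydride reduction; attack anti to the adjacent dimethoxymethyl group should place the new hydroxyl cis to that group and the isopropyl trans (C4).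

Step 4
Reactants: 10 tertiary alcohol from step 3
Product: 12 1-[(1S,2R,3R)-2-(dimethoxymethyl)-3-hydroxy-1-methyl-3-(propan-2-yl)cyclopentyl]ethan-1-one, via epoxysilane 11 (not isolated)
Conditions: mCPBA, NaHCO3, CH2Cl2, 0 → 22 °C; then H2SO4 (cat.), MeOH/H2O (10:1), 22 °C
Reagents that add atoms: m-chloroperbenzoic acid (oxygen of the intermediate epoxide), OOC(=O)c1cccc(Cl)c1; water (carbonyl oxygen), O
Why: Epoxidation of the 1,1-disubstituted vinylsilane, then acid-mediated opening at the silicon-bearing carbon and Peterson-type loss of silanol (α,β-epoxysilane-to-ketone conversion) should unmask the methyl ketone, while the dimethyl acetal persists in methanol.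

Step 5
Reactants: 12 methyl ketone from step 4; 13 acetone
Product: 14 3-hydroxy-1-[(1S,2R,3R)-2-(dimethoxymethyl)-3-hydroxy-1-methyl-3-(propan-2-yl)cyclopentyl]-3-methylbutan-1-one
Conditions: LDA (2.2 equiv), THF, −78 °C; acetone; AcOH, −78 °C
Reagents that add atoms: acetone (13), CC(C)=O
Why: Aldol addition; the methyl group is the only enolisable position of the ketone because C1 is quaternary, so a single lithium enolate forms (the second equivalent of base deprotonates the tertiary alcohol) and adds to acetone.

Step 6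
Reactants: 14 aldol from step 5
Product: 15 1-[(1S,2R,3R)-2-(dimethoxymethyl)-3-hydroxy-1-methyl-3-(propan-2-yl)cyclopentyl]-3-methylbut-2-en-1-one
Conditions: MsCl, Et3N, DMAP (cat.), CH2Cl2, 0 → 22 °C
Reagents that add atoms: none
Why: Mesylation of the less hindered aldol hydroxyl and E1cB elimination should give the conjugated enone; the far more hindered ring carbinol has no adjacent carbonyl and should stay untouched.

Step 7
Reactants: 15 enone acetal from step 6
Product: 16 (1R,2R,5S)-2-hydroxy-5-methyl-5-(3-methylbut-2-enoyl)-2-(propan-2-yl)cyclopentane-1-carbaldehyde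
Conditions: oxalic acid, THF/H2O (4:1), 22 °C
Reagents that add atoms: water, O
Why: Mild acid-catalysed acetal hydrolysis; the aldehyde α-carbon C5 is flanked by two fully substituted carbons and its trans arrangement is also the thermodynamic one, so the configuration should hold.

Step 8
Reactants: 16 keto aldehyde from step 7
Product: 19 (3R,3aS,4S,8aS)-3,4-dihydroxy-6,8a-dimethyl-3-(propan-2-yl)-2,3,3a,4,5,8a-hexahydroazulen-8(1H)-one, via silyl dienol ether 17 (not isolated), via bis(trimethylsilyl) ether 18 (not isolated)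
Conditions: TMSOTf (3), i-Pr2NEt, CH2Cl2, −78 → −20 °C; then citric acid, MeOH, 22 °C
Reagents that add atoms: none
Why: TMSOTf/i-Pr2NEt should silylate the tertiary alcohol and convert the enone, whose only acidic hydrogens are the γ-methyl ones because C1 is quaternary, into the 2-silyloxydiene 17; its terminal carbon C7 then adds to the TMSOTf-activated aldehyde carbon C6 and silyl transfer gives 18, which is desilylated on work-up. The closest known reaction types are the one-pot enol silane formation/Mukaiyama aldol addition and intramolecular vinylogous Mukaiyama aldol cyclisations. The seven-membered ring closes in a 7-(enolendo)-exo-trig mode through the (E)-dienol ether, which should be reached by reversible silylation. The new stereocentre C6 is controlled by the angular C1 methyl: in the chair-like transition state the silylated carbonyl oxygen points away from C1 and the aldehyde hydrogen lies under the methyl, which should give the 6α (4S) alcohol. The step needs γ- over α-selectivity, secured by the γ-preference of silyl dienol ethers and by the trans relation of the arms on C1 and C5 (α-attack through C9 would form a trans-bicyclo[3.3.0]octane); enolisation of the aldehyde should be slow because C5–H sits between two fully substituted carbons.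

Step 9
Reactants: 19 diol enone from step 8; 20 4-methoxybenzoyl chloride
Product: 21 (3R,3aS,4S,8aS)-3-hydroxy-6,8a-dimethyl-8-oxo-3-(propan-2-yl)-1,2,3,3a,4,5,8,8a-octahydroazulen-4-yl 4-methoxybenzoate
Conditions: 4-MeOC6H4COCl, DMAP, pyridine, CH2Cl2, 0 → 22 °C
Reagents that add atoms: 4-methoxybenzoyl chloride (20), COc1ccc(cc1)C(Cl)=O
Why: DMAP-catalysed acylation of the secondary C6 hydroxyl; the tertiary C4 hydroxyl should not react under these conditions.

Step 10
Reactants: 21 keto ester from step 9
Product: 22 (3R,3aS,4S,8S,8aS)-3,8-dihydroxy-6,8a-dimethyl-3-(propan-2-yl)-1,2,3,3a,4,5,8,8a-octahydroazulen-4-yl 4-methoxybenzoate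
Conditions: NaBH4, CeCl3·7H2O, MeOH, −78 °C
Reagents that add atoms: none
Why: Luche 1,2-reduction; hydride should attack C10 along the axial trajectory anti to the angular C1 methyl, giving the pseudo-equatorial 10β (8S) alcohol, the epimer needed for the inversion that follows.

Step 11
Reactants: 22 allylic alcohol from step 10; 23 angelic acid
Product: 24 (3R,3aS,4S,8R,8aS)-3-hydroxy-6,8a-dimethyl-8-{[(2Z)-2-methylbut-2-enoyl]oxy}-3-(propan-2-yl)-1,2,3,3a,4,5,8,8a-octahydroazulen-4-yl 4-methoxybenzoate
Conditions: angelic acid, PPh3, DIAD, toluene, 0 → 22 °C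
Reagents that add atoms: (2Z)-2-methylbut-2-enoic acid (23), C/C=C(/C)C(=O)O
Why: Mitsunobu esterification with inversion; the carboxylate should displace the equatorial oxyphosphonium group from the α face, anti to the C1 methyl, setting 8R, and because the free carboxylate (not an activated acyl species) is the nucleophile the Z-enoate geometry should be kept; the tertiary hydroxyl is inert.

Compound list
1 | 3-methylcyclopent-2-en-1-one | CC1=CC(=O)CC1 | starting material
2 | ethynyltrimethylsilane | C#C[Si](C)(C)C | starting material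
3 | trimethylsilyl trifluoromethanesulfonate | C[Si](C)(C)OS(=O)(=O)C(F)(F)F | starting material
4 | diisobutyl[1-(trimethylsilyl)ethenyl]aluminium | C=C([Si](C)(C)C)[Al](CC(C)C)CC(C)C | intermediate (not isolated)
5 | diisobutylaluminium (3S)-3-methyl-3-[1-(trimethylsilyl)ethenyl]cyclopent-1-en-1-olate | CC(C)C[Al](CC(C)C)OC1=C[C@@](C)(C(=C)[Si](C)(C)C)CC1 | intermediate (not isolated)
6 | trimethyl({(3S)-3-methyl-3-[1-(trimethylsilyl)ethenyl]cyclopent-1-en-1-yl}oxy)silane | C[Si](C)(C)OC1=C[C@@](C)(C(=C)[Si](C)(C)C)CC1 | intermediate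
7 | trimethyl orthoformate | COC(OC)OC | starting material
8 | (2S,3S)-2-(dimethoxymethyl)-3-methyl-3-[1-(trimethylsilyl)ethenyl]cyclopentan-1-one | COC(OC)[C@@H]1[C@@](C)(C(=C)[Si](C)(C)C)CCC1=O | intermediate
9 | isopropylmagnesium chloride | CC(C)[Mg]Cl | starting material
10 | (1R,2R,3S)-2-(dimethoxymethyl)-3-methyl-1-(propan-2-yl)-3-[1-(trimethylsilyl)ethenyl]cyclopentan-1-ol | COC(OC)[C@@H]1[C@@](C)(C(=C)[Si](C)(C)C)CC[C@@]1(O)C(C)C | intermediate
11 | (1R,2R,3S)-2-(dimethoxymethyl)-3-methyl-1-(propan-2-yl)-3-[2-(trimethylsilyl)oxiran-2-yl]cyclopentan-1-ol (both epoxide epimers) | COC(OC)[C@@H]1[C@@](C)(C2(CO2)[Si](C)(C)C)CC[C@@]1(O)C(C)C | intermediate (not isolated)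
12 | 1-[(1S,2R,3R)-2-(dimethoxymethyl)-3-hydroxy-1-methyl-3-(propan-2-yl)cyclopentyl]ethan-1-one | COC(OC)[C@@H]1[C@@](C)(C(C)=O)CC[C@@]1(O)C(C)C | intermediate
13 | acetone | CC(C)=O | starting material
14 | 3-hydroxy-1-[(1S,2R,3R)-2-(dimethoxymethyl)-3-hydroxy-1-methyl-3-(propan-2-yl)cyclopentyl]-3-methylbutan-1-one | COC(OC)[C@@H]1[C@@](C)(C(=O)CC(C)(C)O)CC[C@@]1(O)C(C)C | intermediate
15 | 1-[(1S,2R,3R)-2-(dimethoxymethyl)-3-hydroxy-1-methyl-3-(propan-2-yl)cyclopentyl]-3-methylbut-2-en-1-one | COC(OC)[C@@H]1[C@@](C)(C(=O)C=C(C)C)CC[C@@]1(O)C(C)C | intermediate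
16 | (1R,2R,5S)-2-hydroxy-5-methyl-5-(3-methylbut-2-enoyl)-2-(propan-2-yl)cyclopentane-1-carbaldehyde | O=C[C@@H]1[C@@](C)(C(=O)C=C(C)C)CC[C@@]1(O)C(C)C | intermediate
17 | (1R,2R,5S)-5-methyl-5-[(1E)-3-methyl-1-(trimethylsilyloxy)buta-1,3-dien-1-yl]-2-(propan-2-yl)-2-(trimethylsilyloxy)cyclopentane-1-carbaldehyde | O=C[C@@H]1[C@@](C)(/C(O[Si](C)(C)C)=C\C(C)=C)CC[C@@]1(O[Si](C)(C)C)C(C)C | intermediate (not isolated)
18 | (3R,3aS,4S,8aS)-6,8a-dimethyl-3-(propan-2-yl)-3,4-bis(trimethylsilyloxy)-2,3,3a,4,5,8a-hexahydroazulen-8(1H)-one | O=C1C=C(C)C[C@H](O[Si](C)(C)C)[C@@H]2[C@]1(C)CC[C@@]2(O[Si](C)(C)C)C(C)C | intermediate (not isolated)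
19 | (3R,3aS,4S,8aS)-3,4-dihydroxy-6,8a-dimethyl-3-(propan-2-yl)-2,3,3a,4,5,8a-hexahydroazulen-8(1H)-one | O=C1C=C(C)C[C@H](O)[C@@H]2[C@]1(C)CC[C@@]2(O)C(C)C | intermediate
20 | 4-methoxybenzoyl chloride | COc1ccc(cc1)C(Cl)=O | starting material
21 | (3R,3aS,4S,8aS)-3-hydroxy-6,8a-dimethyl-8-oxo-3-(propan-2-yl)-1,2,3,3a,4,5,8,8a-octahydroazulen-4-yl 4-methoxybenzoate | O=C1C=C(C)C[C@H](OC(=O)c3ccc(OC)cc3)[C@@H]2[C@]1(C)CC[C@@]2(O)C(C)C | intermediate
22 | (3R,3aS,4S,8S,8aS)-3,8-dihydroxy-6,8a-dimethyl-3-(propan-2-yl)-1,2,3,3a,4,5,8,8a-octahydroazulen-4-yl 4-methoxybenzoate | O[C@H]1C=C(C)C[C@H](OC(=O)c3ccc(OC)cc3)[C@@H]2[C@]1(C)CC[C@@]2(O)C(C)C | intermediate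
23 | angelic acid, (2Z)-2-methylbut-2-enoic acid | C/C=C(/C)C(=O)O | starting material
24 | (3R,3aS,4S,8R,8aS)-3-hydroxy-6,8a-dimethyl-8-{[(2Z)-2-methylbut-2-enoyl]oxy}-3-(propan-2-yl)-1,2,3,3a,4,5,8,8a-octahydroazulen-4-yl 4-methoxybenzoate | C/C=C(/C)C(=O)O[C@@H]1C=C(C)C[C@H](OC(=O)c2ccc(OC)cc2)[C@@H]2[C@]1(C)CC[C@@]2(O)C(C)C | target

Total step count: 11. Longest linear sequence: 11 steps (from 1).

Steps most likely to fail

Step 8. The one-pot silylation/aldol may be diverted by silyl enol ether formation at the aldehyde, by slow equilibration of the dienol ether to the reactive (E) geometry, or by loss of water from the product to a dienone. The fallback generates the nucleophile reductively instead of by silylation. It sets out from 15: TMSOTf/Et3N (CH2Cl2, 0 °C) should give the bis-silylated 2-silyloxydiene F1; NBS (THF, −78 °C) should brominate its terminal carbon to give the γ-bromo enone F2 (the (E)-isomer is written; both isomers converge on the same zinc dienolate); oxalic acid in aqueous THF should remove the acetal and the silyl ether to give the bromo keto aldehyde F3; activated zinc (THF, 40 °C), an intramolecular vinylogous Reformatsky reaction under reversible zinc aldolate conditions where the strained α-adduct cannot accumulate, should close the ring and come back to the route at 19.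

Step 11. Displacement at a carbinol carbon next to a quaternary centre may be slow, and the activated alcohol may instead undergo allylic transposition (attack at C8), elimination to a diene, or substitution with retention through an ion pair; the angelate may also isomerise to the tiglate. The fallback replaces the SN2 displacement by ionisation and stereoelectronically controlled capture. It sets out from 22: Cl3CCN with catalytic DBU (CH2Cl2, 0 °C) should give the allylic trichloroacetimidate F4; angelic acid in toluene at 22 °C should protonate the imidate, and the carboxylate should capture the resulting allyl cation at C10 along the axial trajectory anti to the C1 methyl, coming back to the route at 24.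

Step 3. The secondary Grignard reagent may enolise the β-keto acetal, reduce the ketone by β-hydride transfer, or add to the wrong carbonyl face. The fallback uses an sp2 nucleophile that cannot transfer hydride and is less basic, followed by reduction. It sets out from 8: isopropenylmagnesium bromide with CeCl3 (THF, −78 °C) should give the isopropenyl carbinol F5; hydroxyl-directed hydrogenation with [Ir(cod)(PCy3)(py)]PF6 and H2 (CH2Cl2) should saturate the isopropenyl group in preference to the hindered vinylsilane and come back to the route at 10.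

Further compounds
F1 | step 8 | trimethylsilyl dienol ether and tertiary trimethylsilyl ether of 15, (1Z)-isomer | COC(OC)[C@@H]1[C@@](C)(/C(O[Si](C)(C)C)=C/C(C)=C)CC[C@@]1(O[Si](C)(C)C)C(C)C
F2 | step 8 | (2E)-4-bromo-1-[(1S,2R,3R)-2-(dimethoxymethyl)-1-methyl-3-(propan-2-yl)-3-(trimethylsilyloxy)cyclopentyl]-3-methylbut-2-en-1-one | COC(OC)[C@@H]1[C@@](C)(C(=O)/C=C(\C)CBr)CC[C@@]1(O[Si](C)(C)C)C(C)C
F3 | step 8 | (1R,2R,5S)-5-[(2E)-4-bromo-3-methylbut-2-enoyl]-2-hydroxy-5-methyl-2-(propan-2-yl)cyclopentane-1-carbaldehyde | O=C[C@@H]1[C@@](C)(C(=O)/C=C(\C)CBr)CC[C@@]1(O)C(C)C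
F4 | step 11 | 2,2,2-trichloroacetimidate of the 8S (10β) alcohol 22 | N=C(O[C@H]1C=C(C)C[C@H](OC(=O)c3ccc(OC)cc3)[C@@H]2[C@]1(C)CC[C@@]2(O)C(C)C)C(Cl)(Cl)Cl
F5 | step 3 | (1S,2R,3S)-2-(dimethoxymethyl)-3-methyl-1-(prop-1-en-2-yl)-3-[1-(trimethylsilyl)ethenyl]cyclopentan-1-ol | COC(OC)[C@@H]1[C@@](C)(C(=C)[Si](C)(C)C)CC[C@@]1(O)C(C)=C
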